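## Retrosynthetic overview

1. The target comes from a protected macrocyclic ketone by desilylation, acetylation of the C2 and C14 hydroxyls and release of the C20 alcohol.
2. The ten-membered ring is closed last, at C9–C10, by a ruthenium-hydride-catalysed intramolecular hydroacylation of a ring-A 1,3-diene by the C9 aldehyde (sets C10).
3. The two fragments are joined at C4–C5 by a B-alkyl Suzuki–Miyaura coupling of the ring-A vinyl carbinol with a (Z)-vinyl iodide.
4. Ring-A fragment: iridium-catalysed tert-(hydroxy)prenylation (C1, C14), anti-selective 1,3-reduction (C2), ring-closing metathesis (ring A), palladium-catalysed elimination to the diene.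
5. Lactone fragment: Sharpless epoxidation and titanium-mediated acrylate opening (C7), copper-hydride reductive aldol lactonisation (C8, C17; lactone ring).

Assumption 1: the target is taken exactly as the given SMILES, (1S,2S,5Z,7S,8S,10S,14S,17R) in briarane numbering, and C1–C20 below are these numbers (C1 quaternary carbon with CH3-15, C2 and C14 acetoxy carbons, C5=C6 Z-alkene, C7 lactone O–CH, C8 tertiary carbinol, C9 ketone, C10 ring-fusion CH, C11=C12 ring-A alkene with C20 on C11, C17 lactone CH(CH3), C19 lactone C=O).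

Assumption 2: the iridium-catalysed step gives the adduct with the secondary OH anti to CH2OH, and (R)-Tol-BINAP gives the absolute sense drawn; if the sense proves opposite, the antipodal ligand is used.

Abbreviations: TBS = tert-butyldimethylsilyl, TES = triethylsilyl, PMB = 4-methoxybenzyl.

## Route

Step 1
Reactants: 1 3,3-dimethoxypropan-1-ol; 2 2-methyl-2-vinyloxirane (isoprene monoxide, racemic)
Product: 3 (2S,3S)-5,5-dimethoxy-2-methyl-2-vinylpentane-1,3-diol
Conditions: Ir(η3-allyl)[(R)-Tol-BINAP](C,O-4-cyano-3-nitrobenzoate) (5 mol %, preformed from [Ir(cod)Cl]2), K3PO4 (5 mol %), THF, 60 °C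
Reagents that add atoms: none
Why: Iridium-catalysed transfer-hydrogenative tert-(hydroxy)prenylation (carbonyl allylation from the alcohol oxidation level), in which 1 is dehydrogenated to the aldehyde and the π-allyl iridium from 2 adds through a closed chair transition state, so that C14 and the quaternary C1 are set together (OH anti to CH2OH) under ligand control, both epoxide enantiomers converging.

Step 2
Reactants: 3 (2S,3S)-5,5-dimethoxy-2-methyl-2-vinylpentane-1,3-diol
Product: 4 (2R,3S)-3-hydroxy-5,5-dimethoxy-2-methyl-2-vinylpentanal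
Conditions: TEMPO (10 mol %), PhI(OAc)2 (1.1 equiv), CH2Cl2, rt
Reagents that add atoms: none
Why: Oxoammonium (TEMPO) oxidation is selective for the primary alcohol, and the α-quaternary β-hydroxy aldehyde cannot dehydrate or epimerise.

Step 3
Reactants: 4 (2R,3S)-3-hydroxy-5,5-dimethoxy-2-methyl-2-vinylpentanal
Product: 5 (4R,5S)-7,7-dimethoxy-4-methyl-4-vinylhept-1-ene-3,5-diol (C2 epimers)
Conditions: CH2=CHMgBr (3 equiv), THF, −78 °C; aq. NH4Cl
Reagents that add atoms: vinylmagnesium bromide, C=C[Mg]Br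
Why: Grignard 1,2-addition to the aldehyde after deprotonation of the C14 hydroxyl, the new C2 centre being erased in step 4.

Step 4
Reactants: 5 (4R,5S)-7,7-dimethoxy-4-methyl-4-vinylhept-1-ene-3,5-diol (C2 epimers)
Product: 6 (4R,5S)-5-hydroxy-7,7-dimethoxy-4-methyl-4-vinylhept-1-en-3-one
Conditions: MnO2 (20 equiv), CH2Cl2, rt
Reagents that add atoms: none
Why: MnO2 oxidises only the allylic C2 alcohol, leaving the non-allylic C14 alcohol for the directed reduction.

Step 5
Reactants: 6 (4R,5S)-5-hydroxy-7,7-dimethoxy-4-methyl-4-vinylhept-1-en-3-one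
Product: 7 (3S,4R,5S)-7,7-dimethoxy-4-methyl-4-vinylhept-1-ene-3,5-diol
Conditions: Me4NBH(OAc)3 (5 equiv), MeCN–AcOH (2:1), −30 °C
Reagents that add atoms: none
Why: Evans–Saksena reduction, in which the C14 alkoxy(diacetoxy)borohydride delivers hydride intramolecularly through a chair transition state to give the 1,3-anti diol, setting C2.

Step 6
Reactants: 7 (3S,4R,5S)-7,7-dimethoxy-4-methyl-4-vinylhept-1-ene-3,5-diol
Product: 8 (3S,4R,5S)-3,5-bis(TBS-oxy)-7,7-dimethoxy-4-methyl-4-vinylhept-1-ene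
Conditions: TBSOTf (3 equiv), 2,6-lutidine (5 equiv), CH2Cl2, −78 → −20 °C
Reagents that add atoms: tert-butyldimethylsilyl triflate, CC(C)(C)[Si](C)(C)OS(=O)(=O)C(F)(F)F
Why: Silyl triflate silylation of the two hindered secondary alcohols; any acetal that is cleaved converges in step 7.

Step 7
Reactants: 8 (3S,4R,5S)-3,5-bis(TBS-oxy)-7,7-dimethoxy-4-methyl-4-vinylhept-1-ene
Product: 9 (3S,4R,5S)-3,5-bis(TBS-oxy)-4-methyl-4-vinylhept-6-enal
Conditions: PPTS (0.2 equiv), acetone–H2O (9:1), 50 °C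
Reagents that add atoms: water, O
Why: Mild acid hydrolysis of the dimethyl acetal to the C12 aldehyde, which the hindered secondary TBS ethers survive.

Step 8
Reactants: 10 2-bromoprop-2-en-1-ol
Product: 11 1-[(2-bromoallyloxy)methyl]-4-methoxybenzene (2-bromoallyl PMB ether)
Conditions: NaH, PMBCl, Bu4NI (cat.), THF–DMF, 0 °C → rt
Reagents that add atoms: 4-methoxybenzyl chloride, COc1ccc(CCl)cc1
Why: Williamson etherification protects the future C20 oxygen.

Step 9
Reactants: 11 2-bromoallyl PMB ether; 9 (3S,4R,5S)-3,5-bis(TBS-oxy)-4-methyl-4-vinylhept-6-enal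
Product: 14 (5S,6R,7S)-5,7-bis(TBS-oxy)-2-(PMB-oxymethyl)-6-methyl-6-vinylnona-1,8-dien-3-yl methyl carbonate (C12 epimers), via 2-lithioallyl PMB ether 12 (not isolated), via lithium alkoxide 13 (not isolated)
Conditions: 11, t-BuLi (2 equiv), Et2O, −78 °C; then 9, −78 °C; then ClCO2Me, −78 → 0 °C
Reagents that add atoms: methyl chloroformate, COC(=O)Cl
Why: Bromine–lithium exchange, 1,2-addition of the vinyllithium to the aldehyde (C11–C12 bond) and acylation of the alkoxide in the same flask; the C12 configuration is irrelevant because C12 becomes sp2 in step 11.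

Step 10
Reactants: 14 (5S,6R,7S)-5,7-bis(TBS-oxy)-2-(PMB-oxymethyl)-6-methyl-6-vinylnona-1,8-dien-3-yl methyl carbonate (C12 epimers)
Product: 15 ring-A carbonate: methyl [5-(TBS-oxy)-2-(PMB-oxymethyl)-4-methyl-4-((S)-1-(TBS-oxy)allyl)cyclohex-2-enyl] carbonate (C12 epimers; C1 and C14 as in the target)
Conditions: (H2IMes)Cl2Ru=CH(C6H4-2-OiPr) (second-generation Hoveyda–Grubbs catalyst, 5 mol %), toluene (0.005 M), 80 °C
Reagents that add atoms: none
Why: Ring-closing metathesis between the C10 vinyl and the C11 methylene closes the six-membered ring A, which is favoured over the seven-membered closure open to the hindered C3=C4 vinyl.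

Step 11
Reactants: 15 ring-A carbonate (C12 epimers)
Product: 16 ring-A diene: (5S,6S)-5-(TBS-oxy)-2-(PMB-oxymethyl)-6-methyl-6-[(S)-1-(TBS-oxy)allyl]cyclohexa-1,3-diene
Conditions: Pd(OAc)2 (5 mol %), PPh3 (20 mol %), 1,4-dioxane, 90 °C
Reagents that add atoms: none
Why: Tsuji-type palladium-catalysed elimination, in which zerovalent palladium ionises the allylic carbonate to the C10–C12 π-allyl complex and the only available β-hydrogens (on C13) give the single C10=C11–C12=C13 diene from both epimers.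

Step 12
Reactants: 17 but-2-yn-1-ol
Product: 19 (Z)-3-iodobut-2-en-1-ol, via sodium alkenylalanate 18 (not isolated)
Conditions: NaAlH2(OCH2CH2OMe)2 (1.5 equiv), THF, 0 °C → rt; then I2 (2 equiv), −78 → 0 °C
Reagents that add atoms: iodine, II
Why: Hydroxyl-directed trans-hydroalumination gives the cyclic alkenylalanate, whose iodinolysis with retention fixes the Z geometry of the future C5=C6 alkene.

Step 13
Reactants: 19 (Z)-3-iodobut-2-en-1-ol
Product: 21 ethyl (2E,4Z)-5-iodohexa-2,4-dienoate, via (Z)-3-iodobut-2-enal 20 (not isolated)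
Conditions: MnO2 (10 equiv), Ph3P=CHCO2Et (1.2 equiv), CH2Cl2, rt
Reagents that add atoms: ethyl (triphenylphosphoranylidene)acetate, CCOC(=O)C=P(c1ccccc1)(c1ccccc1)c1ccccc1
Why: Tandem allylic oxidation–Wittig olefination traps the isomerisation-prone Z-iodoenal as it forms, the stabilised ylide giving the E alkene.

Step 14
Reactants: 21 ethyl (2E,4Z)-5-iodohexa-2,4-dienoate
Product: 22 (2E,4Z)-5-iodohexa-2,4-dien-1-ol
Conditions: i-Bu2AlH (2.2 equiv), CH2Cl2, −78 °C; aq. potassium sodium tartrate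
Reagents that add atoms: none
Why: 1,2-Reduction of the ester to the allylic alcohol without touching the vinyl iodide.

Step 15
Reactants: 22 (2E,4Z)-5-iodohexa-2,4-dien-1-ol
Product: 23 [(2R,3R)-3-((Z)-2-iodoprop-1-enyl)oxiran-2-yl]methanol
Conditions: Ti(OiPr)4 (10 mol %), D-(−)-diethyl tartrate (12 mol %), t-BuOOH (2 equiv), 4 Å molecular sieves, CH2Cl2, −20 °C
Reagents that add atoms: tert-butyl hydroperoxide, CC(C)(C)OO
Why: Sharpless asymmetric epoxidation of the allylic alcohol alkene only, the D-tartrate giving the (2R,3R) epoxide that carries the C7 oxygen stereochemistry.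

Step 16
Reactants: 23 [(2R,3R)-3-((Z)-2-iodoprop-1-enyl)oxiran-2-yl]methanol; 24 acrylic acid
Product: 25 (2R,3S,4Z)-1,2-dihydroxy-5-iodohex-4-en-3-yl prop-2-enoate
Conditions: 24 (1.5 equiv), Ti(OiPr)4 (1.5 equiv), CH2Cl2, 0 °C → rt
Reagents that add atoms: none
Why: Titanium-mediated opening of the 2,3-epoxy alcohol by the carboxylate at the allylic C3 position (C7) with inversion sets C7 in the target configuration.

Step 17
Reactants: 25 (2R,3S,4Z)-1,2-dihydroxy-5-iodohex-4-en-3-yl prop-2-enoate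
Product: 26 (2R,3S,4Z)-2-hydroxy-5-iodo-1-(TES-oxy)hex-4-en-3-yl prop-2-enoate
Conditions: Et3SiCl (1.05 equiv), imidazole, CH2Cl2, −40 °C
Reagents that add atoms: chlorotriethylsilane, CC[Si](Cl)(CC)CC
Why: Silylation is selective for the primary C9 hydroxyl over the secondary C8 hydroxyl at low temperature.

Step 18
Reactants: 26 (2R,3S,4Z)-2-hydroxy-5-iodo-1-(TES-oxy)hex-4-en-3-yl prop-2-enoate
Product: 27 (3S,4Z)-5-iodo-2-oxo-1-(TES-oxy)hex-4-en-3-yl prop-2-enoate
Conditions: Dess–Martin periodinane, NaHCO3, CH2Cl2, 0 °C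
Reagents that add atoms: none
Why: Non-basic Dess–Martin oxidation gives the C8 ketone without epimerising the acidic C7 hydrogen.

Step 19
Reactants: 27 (3S,4Z)-5-iodo-2-oxo-1-(TES-oxy)hex-4-en-3-yl prop-2-enoate
Product: 29 (3R,4R,5S)-4-hydroxy-4-(hydroxymethyl)-5-[(Z)-2-iodoprop-1-enyl]-3-methyloxolan-2-one, via silyl aldolate 28 (not isolated)
Conditions: Cu(OAc)2·H2O (5 mol %), rac-BINAP (5 mol %), (HMe2Si)2O (1.5 equiv), THF, 0 °C → rt; then Et3N·3HF, THF, rt
Reagents that add atoms: none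
Why: Copper-hydride-catalysed reductive aldol cyclisation, in which conjugate reduction of the acrylate gives the Z copper enolate that adds to the C8 ketone through a chelated transition state, placing C9 trans to the C7 alkenyl group and the C17 methyl cis to the new C8 hydroxyl (sets C8 and C17, forms the lactone ring).

Step 20
Reactants: 29 (3R,4R,5S)-4-hydroxy-4-(hydroxymethyl)-5-[(Z)-2-iodoprop-1-enyl]-3-methyloxolan-2-one
Product: 30 bis-TES ether of 29 (C8–OTES and C9–OTES)
Conditions: Et3SiOTf (3 equiv), 2,6-lutidine, CH2Cl2, −78 → 0 °C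
Reagents that add atoms: triethylsilyl triflate, CC[Si](CC)(CC)OS(=O)(=O)C(F)(F)F
Why: Silyl triflate silylates both the primary and the tertiary hydroxyl.

Step 21
Reactants: 30 bis-TES ether of 29
Product: 32 lactone aldehyde: 3-methyl-2-oxo-5-[(Z)-2-iodoprop-1-enyl]-4-(TES-oxy)oxolane-4-carbaldehyde (C7 and C8 and C17 as in the target), via alkoxysulfonium chloride 31 (not isolated)
Conditions: (COCl)2, DMSO, CH2Cl2, −78 → −40 °C; then Et3N, −78 °C → rt
Reagents that add atoms: none
Why: Swern conditions cleave and oxidise a primary TES ether directly to the aldehyde while the tertiary TES ether stays, so the free tertiary α-hydroxy aldehyde is never formed.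

Step 22
Reactants: 16 ring-A diene; 32 lactone aldehyde
Product: 34 seco diene aldehyde (C4–C5 joined; full C1–C20 skeleton lacking the C9–C10 bond), via B-alkyl-9-BBN borane 33 (not isolated)
Conditions: 16, 9-BBN (1.5 equiv), THF, rt; then 32, PdCl2(dppf) (10 mol %), AsPh3 (10 mol %), aq. K3PO4, DMF, rt
Reagents that add atoms: none
Why: B-alkyl Suzuki–Miyaura coupling, in which 9-BBN hydroborates only the terminal C3=C4 alkene (boron on C4) and the alkylborane couples with the vinyl iodide with retention of the Z geometry.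

Step 23
Reactants: 34 seco diene aldehyde
Product: 35 macrocyclic ketone: 2,14-bis-O-TBS, 8-O-TES, 20-O-PMB derivative of the dideacetyl target
Conditions: RuHCl(CO)(PPh3)3 (10 mol %), toluene (0.002 M), 110 °C
Reagents that add atoms: none
Why: Proposed new method: a macrocyclising diene hydroacylation under ruthenium hydride catalysis, in which Ru–H adds across the less hindered C12=C13 bond (hydride to C13) to give the C10–C11–C12 allylruthenium, whose σ-form at C12 adds the tethered aldehyde at C10 through a closed six-membered transition state, and β-hydride elimination of the ruthenium alkoxide gives the C9 ketone and returns Ru–H; the diene cannot isomerise because C1 is quaternary, and C–C bond formation on the C10 face that carries CH3-15 (opposite the C1–C2 bond and the C14 silyloxy group) gives the trans ring fusion (10S); the closest known reaction is the ruthenium-catalysed intermolecular hydroacylation of acyclic 1,3-dienes with aldehydes to β,γ-unsaturated ketones, which has not been shown intramolecularly, for a ten-membered ring or on a cyclohexadiene.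

Step 24
Reactants: 35 macrocyclic ketone
Product: 36 20-O-PMB ether of the 2,14-dideacetyl target (2,8,14-triol)
Conditions: HF·pyridine, pyridine, THF, 0 °C → rt
Reagents that add atoms: none
Why: Buffered fluoride desilylation removes the two TBS ethers and the tertiary TES ether and leaves the PMB ether, the lactone and the β,γ-unsaturated ketone.

Step 25
Reactants: 36 20-O-PMB ether of the 2,14-dideacetyl target
Product: 37 20-O-PMB ether of the target
Conditions: Ac2O, pyridine, DMAP (cat.), CH2Cl2, rt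
Reagents that add atoms: acetic anhydride, CC(=O)OC(C)=O
Why: DMAP-catalysed acetylation of the two secondary alcohols, the hindered tertiary C8 α-ketol hydroxyl being inert under these conditions.

Step 26
Reactants: 37 20-O-PMB ether of the target
Product: 38 CNP0140109.1 (target)
Conditions: DDQ (1.5 equiv), CH2Cl2–pH 7 buffer (10:1), 0 °C
Reagents that add atoms: none
Why: Oxidative cleavage of the PMB ether by DDQ releases the primary allylic C20 alcohol under neutral conditions that the acetates and the ketone tolerate.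

## Compound list

1 | 3,3-dimethoxypropan-1-ol | COC(OC)CCO | starting material
2 | 2-methyl-2-vinyloxirane (racemic) | CC1(C=C)CO1 | starting material
3 | (2S,3S)-5,5-dimethoxy-2-methyl-2-vinylpentane-1,3-diol | COC(OC)C[C@H](O)[C@](C)(CO)C=C | intermediate
4 | (2R,3S)-3-hydroxy-5,5-dimethoxy-2-methyl-2-vinylpentanal | COC(OC)C[C@H](O)[C@](C)(C=O)C=C | intermediate
5 | (4R,5S)-7,7-dimethoxy-4-methyl-4-vinylhept-1-ene-3,5-diol (C2 epimers) | COC(OC)C[C@H](O)[C@](C)(C(O)C=C)C=C | intermediate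
6 | (4R,5S)-5-hydroxy-7,7-dimethoxy-4-methyl-4-vinylhept-1-en-3-one | COC(OC)C[C@H](O)[C@](C)(C(=O)C=C)C=C | intermediate
7 | (3S,4R,5S)-7,7-dimethoxy-4-methyl-4-vinylhept-1-ene-3,5-diol | COC(OC)C[C@H](O)[C@](C)([C@@H](O)C=C)C=C | intermediate
8 | (3S,4R,5S)-3,5-bis(TBS-oxy)-7,7-dimethoxy-4-methyl-4-vinylhept-1-ene | COC(OC)C[C@H](O[Si](C)(C)C(C)(C)C)[C@](C)([C@@H](O[Si](C)(C)C(C)(C)C)C=C)C=C | intermediate
9 | (3S,4R,5S)-3,5-bis(TBS-oxy)-4-methyl-4-vinylhept-6-enal | O=CC[C@H](O[Si](C)(C)C(C)(C)C)[C@](C)([C@@H](O[Si](C)(C)C(C)(C)C)C=C)C=C | intermediate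
10 | 2-bromoprop-2-en-1-ol | OCC(Br)=C | starting material
11 | 2-bromoallyl PMB ether | C=C(Br)COCc1ccc(OC)cc1 | intermediate
12 | 2-lithioallyl PMB ether (formed in the flask) | [Li]C(=C)COCc1ccc(OC)cc1 | intermediate
13 | lithium alkoxide of the C12 carbinol (formed in the flask, C12 epimers) | [Li]OC(C[C@H](O[Si](C)(C)C(C)(C)C)[C@](C)([C@@H](O[Si](C)(C)C(C)(C)C)C=C)C=C)C(=C)COCc1ccc(OC)cc1 | intermediate
14 | (5S,6R,7S)-5,7-bis(TBS-oxy)-2-(PMB-oxymethyl)-6-methyl-6-vinylnona-1,8-dien-3-yl methyl carbonate (C12 epimers) | COC(=O)OC(C[C@H](O[Si](C)(C)C(C)(C)C)[C@](C)([C@@H](O[Si](C)(C)C(C)(C)C)C=C)C=C)C(=C)COCc1ccc(OC)cc1 | intermediate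
15 | ring-A carbonate: methyl [5-(TBS-oxy)-2-(PMB-oxymethyl)-4-methyl-4-((S)-1-(TBS-oxy)allyl)cyclohex-2-enyl] carbonate (C12 epimers) | CC(C)(C)[Si](C)(C)O[C@H]1CC(OC(=O)OC)C(COCc2ccc(OC)cc2)=C[C@@]1(C)[C@@H](O[Si](C)(C)C(C)(C)C)C=C | intermediate
16 | ring-A diene: (5S,6S)-5-(TBS-oxy)-2-(PMB-oxymethyl)-6-methyl-6-[(S)-1-(TBS-oxy)allyl]cyclohexa-1,3-diene | CC(C)(C)[Si](C)(C)O[C@H]1C=CC(COCc2ccc(OC)cc2)=C[C@@]1(C)[C@@H](O[Si](C)(C)C(C)(C)C)C=C | intermediate
17 | but-2-yn-1-ol | CC#CCO | starting material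
18 | sodium cyclic alkenylalanate from 17 (formed in the flask) | CC1=CCO[Al-]1(OCCOC)OCCOC.[Na+] | intermediate
19 | (Z)-3-iodobut-2-en-1-ol | C/C(I)=C/CO | intermediate
20 | (Z)-3-iodobut-2-enal (formed in the flask) | C/C(I)=C/C=O | intermediate
21 | ethyl (2E,4Z)-5-iodohexa-2,4-dienoate | CCOC(=O)/C=C/C=C(/C)I | intermediate
22 | (2E,4Z)-5-iodohexa-2,4-dien-1-ol | OC/C=C/C=C(/C)I | intermediate
23 | [(2R,3R)-3-((Z)-2-iodoprop-1-enyl)oxiran-2-yl]methanol | OC[C@H]1O[C@@H]1/C=C(/C)I | intermediate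
24 | acrylic acid | C=CC(=O)O | starting material
25 | (2R,3S,4Z)-1,2-dihydroxy-5-iodohex-4-en-3-yl prop-2-enoate | OC[C@@H](O)[C@@H](OC(=O)C=C)/C=C(/C)I | intermediate
26 | (2R,3S,4Z)-2-hydroxy-5-iodo-1-(TES-oxy)hex-4-en-3-yl prop-2-enoate | CC[Si](CC)(CC)OC[C@@H](O)[C@@H](OC(=O)C=C)/C=C(/C)I | intermediate
27 | (3S,4Z)-5-iodo-2-oxo-1-(TES-oxy)hex-4-en-3-yl prop-2-enoate | CC[Si](CC)(CC)OCC(=O)[C@@H](OC(=O)C=C)/C=C(/C)I | intermediate
28 | silyl aldolate: 8-O-(1,1,3,3-tetramethyldisiloxanyl), 9-O-TES lactone (formed in the flask) | CC[Si](CC)(CC)OC[C@@]1(O[Si](C)(C)O[SiH](C)C)[C@H](/C=C(/C)I)OC(=O)[C@@H]1C | intermediate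
29 | (3R,4R,5S)-4-hydroxy-4-(hydroxymethyl)-5-[(Z)-2-iodoprop-1-enyl]-3-methyloxolan-2-one | OC[C@@]1(O)[C@H](/C=C(/C)I)OC(=O)[C@@H]1C | intermediate
30 | bis-TES ether of 29 | CC[Si](CC)(CC)OC[C@@]1(O[Si](CC)(CC)CC)[C@H](/C=C(/C)I)OC(=O)[C@@H]1C | intermediate
31 | dimethyl(alkoxy)sulfonium chloride of the C9 oxygen (formed in the flask) | C[S+](C)OC[C@@]1(O[Si](CC)(CC)CC)[C@H](/C=C(/C)I)OC(=O)[C@@H]1C.[Cl-] | intermediate
32 | lactone aldehyde: 3-methyl-2-oxo-5-[(Z)-2-iodoprop-1-enyl]-4-(TES-oxy)oxolane-4-carbaldehyde | O=C[C@@]1(O[Si](CC)(CC)CC)[C@H](/C=C(/C)I)OC(=O)[C@@H]1C | intermediate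
33 | B-alkyl-9-BBN borane from 16 (boron on C4, formed in the flask) | CC(C)(C)[Si](C)(C)O[C@H]1C=CC(COCc2ccc(OC)cc2)=C[C@@]1(C)[C@@H](O[Si](C)(C)C(C)(C)C)CCB3C4CCCC3CCC4 | intermediate
34 | seco diene aldehyde | O=C[C@@]1(O[Si](CC)(CC)CC)[C@H](/C=C(/C)CC[C@H](O[Si](C)(C)C(C)(C)C)[C@]2(C)C=C(COCc3ccc(OC)cc3)C=C[C@@H]2O[Si](C)(C)C(C)(C)C)OC(=O)[C@@H]1C | intermediate
35 | macrocyclic ketone (2,14-bis-O-TBS, 8-O-TES, 20-O-PMB) | CC(C)(C)[Si](C)(C)O[C@H]1CC=C(COCc4ccc(OC)cc4)[C@@H]2C(=O)[C@@]3(O[Si](CC)(CC)CC)[C@H](/C=C(/C)CC[C@H](O[Si](C)(C)C(C)(C)C)[C@]21C)OC(=O)[C@@H]3C | intermediate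
36 | 20-O-PMB ether of the 2,14-dideacetyl target | O[C@H]1CC=C(COCc4ccc(OC)cc4)[C@@H]2C(=O)[C@@]3(O)[C@H](/C=C(/C)CC[C@H](O)[C@]21C)OC(=O)[C@@H]3C | intermediate
37 | 20-O-PMB ether of the target | CC(=O)O[C@H]1CC=C(COCc4ccc(OC)cc4)[C@@H]2C(=O)[C@@]3(O)[C@H](/C=C(/C)CC[C@H](OC(C)=O)[C@]21C)OC(=O)[C@@H]3C | intermediate
38 | CNP0140109.1, (1S,2S,5Z,7S,8S,10S,14S,17R)-2,14-diacetoxy-8,20-dihydroxy-9-oxobriara-5,11-dien-19,7-olide | CC(=O)O[C@H]1CC=C(CO)[C@@H]2C(=O)[C@@]3(O)[C@H](/C=C(/C)CC[C@H](OC(C)=O)[C@]21C)OC(=O)[C@@H]3C | target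

## Step count and risks

Total step count: 26.
Longest linear sequence: 15 steps (steps 1–7, 9–11 and 22–26; the lactone branch, steps 12–21 and 22–26, is equally long).

Three steps most likely to fail:

Step 23 (the new ruthenium hydride macrocyclisation). Risks are no turnover with the hindered α-silyloxy aldehyde, hydride addition at the wrong diene terminus, or the C10 epimer. Fallback with known chemistry: a chromium-mediated intramolecular allylation of the Nozaki–Hiyama type, established for ten-membered carbocycles. It sets out from 15. K2CO3 in MeOH cleaves the carbonate to the ring-A allylic alcohol F1 (C12 epimers). Hydroboration with 9-BBN (2.5 equiv) and coupling with 32 under the conditions of step 22 give the seco hydroxy aldehyde F2. MsCl, LiCl and 2,4,6-collidine in DMF at 0 °C give the allylic chloride F3. CrCl2 (6 equiv) with catalytic LiI in THF at 0.002 M forms the allylchromium (trivalent chromium) at C12, which adds to the aldehyde through C10 and gives the macrocyclic C9 alcohol F4 (C9 epimers). Dess–Martin oxidation then gives 35, where the fallback returns to the route.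

Step 19 (copper hydride reductive aldol lactonisation). Risks are competing reduction of the activated ketone and modest facial selectivity at C8. Fallback: generate the ester enolate by C–Br reduction instead (intramolecular Reformatsky reaction). It sets out from 23. Ti(OiPr)4 and racemic 2-bromopropanoic acid (CC(Br)C(=O)O) open the epoxide at C7 to the bromopropanoate diol F5. Et3SiCl and imidazole give the primary TES ether F6, and Dess–Martin oxidation gives the bromopropanoyloxy ketone F7. SmI2 (2.2 equiv) in THF at −78 °C gives the hydroxy lactone F8 through a samarium enolate chelated to the C8 ketone. Et3SiOTf and 2,6-lutidine then give 30, where it returns.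

Step 22 (B-alkyl Suzuki union). Risks are slow transmetalation of the hindered β-silyloxy alkylborane and loss of the aldehyde under aqueous base. Fallback: make the C4 nucleophile as a discrete alkylzinc and couple under anhydrous Negishi conditions. It sets out from 16. 9-BBN followed by NaBO3·4H2O gives the primary alcohol F9. I2, PPh3 and imidazole give the primary iodide F10. Zinc dust and LiCl in THF at 40 °C give the alkylzinc iodide F11. Pd(PPh3)4 (5 mol %, zerovalent palladium) and 32 in THF at rt then give 34, where it returns.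

## Further compounds

F1 | step 23 | ring-A allylic alcohol (C12 epimers) | CC(C)(C)[Si](C)(C)O[C@H]1CC(O)C(COCc2ccc(OC)cc2)=C[C@@]1(C)[C@@H](O[Si](C)(C)C(C)(C)C)C=C
F2 | step 23 | seco hydroxy aldehyde (C12 epimers) | O=C[C@@]1(O[Si](CC)(CC)CC)[C@H](/C=C(/C)CC[C@H](O[Si](C)(C)C(C)(C)C)[C@]2(C)C=C(COCc3ccc(OC)cc3)C(O)C[C@@H]2O[Si](C)(C)C(C)(C)C)OC(=O)[C@@H]1C
F3 | step 23 | seco allylic chloride (C12 epimers) | O=C[C@@]1(O[Si](CC)(CC)CC)[C@H](/C=C(/C)CC[C@H](O[Si](C)(C)C(C)(C)C)[C@]2(C)C=C(COCc3ccc(OC)cc3)C(Cl)C[C@@H]2O[Si](C)(C)C(C)(C)C)OC(=O)[C@@H]1C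
F4 | step 23 | macrocyclic C9 alcohol (C9 epimers) | CC(C)(C)[Si](C)(C)O[C@H]1CC=C(COCc4ccc(OC)cc4)[C@@H]2C(O)[C@@]3(O[Si](CC)(CC)CC)[C@H](/C=C(/C)CC[C@H](O[Si](C)(C)C(C)(C)C)[C@]21C)OC(=O)[C@@H]3C
F5 | step 19 | (2R,3S,4Z)-1,2-dihydroxy-5-iodohex-4-en-3-yl 2-bromopropanoate (epimers at the C–Br carbon) | OC[C@@H](O)[C@@H](OC(=O)C(C)Br)/C=C(/C)I
F6 | step 19 | primary TES ether of F5 | CC[Si](CC)(CC)OC[C@@H](O)[C@@H](OC(=O)C(C)Br)/C=C(/C)I
F7 | step 19 | (3S,4Z)-5-iodo-2-oxo-1-(TES-oxy)hex-4-en-3-yl 2-bromopropanoate | CC[Si](CC)(CC)OCC(=O)[C@@H](OC(=O)C(C)Br)/C=C(/C)I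
F8 | step 19 | hydroxy lactone with C9–OTES | CC[Si](CC)(CC)OC[C@@]1(O)[C@H](/C=C(/C)I)OC(=O)[C@@H]1C
F9 | step 22 | ring-A diene C4 primary alcohol | CC(C)(C)[Si](C)(C)O[C@H]1C=CC(COCc2ccc(OC)cc2)=C[C@@]1(C)[C@@H](O[Si](C)(C)C(C)(C)C)CCO
F10 | step 22 | ring-A diene C4 primary iodide | CC(C)(C)[Si](C)(C)O[C@H]1C=CC(COCc2ccc(OC)cc2)=C[C@@]1(C)[C@@H](O[Si](C)(C)C(C)(C)C)CCI
F11 | step 22 | ring-A diene C4 alkylzinc iodide | CC(C)(C)[Si](C)(C)O[C@H]1C=CC(COCc2ccc(OC)cc2)=C[C@@]1(C)[C@@H](O[Si](C)(C)C(C)(C)C)CC[Zn]I
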